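**Retrosynthetic overview**
1. The methylene bridge is made last: target ⇒ chiral ring A Mannich base 9 (a latent 6-methylidene trione) + ring B arene 14.
2. Key C–C bond: the quaternary C4–prenyl bond. The fully substituted aromatic Mannich base 6 is dearomatized as an O-bound λ3-iodane (an enolonium/phenoxenium equivalent) and attacked by the nucleophilic allylsilane 7 under a chiral aryl iodane; this sets (4R).
3. 6 ⇒ Mannich reaction (CH2O, Me2NH) on 3 ⇒ Friedel–Crafts acylation of 2-methylphloroglucinol 1 with hexanoyl chloride 2. The CH2NMe2 group blocks the last ring C–H during the oxidation and later becomes the bridge carbon.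
4. 14 ⇒ 4-O-methylation of 12 ⇒ Friedel–Crafts acylation of phloroglucinol 10 with butanoyl chloride 11.
5. Rings: no ring is built. Both six-membered rings are bought as phloroglucinols; ring B stays aromatic and ring A is dearomatized in the key step.

Assumption: the chiral reagent Ar*I(OCOCF3)2 (one operation from the purchasable iodoarene with KHSO5 in CF3CO2H) and silane 7 (purchasable, otherwise one operation from prenylmagnesium chloride and Me3SiCl) are handled as stock reagents and are not counted as route steps.

Ar*I = C2-symmetric 2,6-bis[1-(mesitylcarbamoyl)ethoxy]iodobenzene.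

**Route**

Step 1
Reactants: 1 2-methylbenzene-1,3,5-triol (2-methylphloroglucinol); 2 hexanoyl chloride
Product: 3 1-(2,4,6-trihydroxy-3-methylphenyl)hexan-1-one
Conditions: AlCl3 (3.5 equiv), PhNO2, 65 °C; ice/aq. HCl quench
Reagents that add atoms: hexanoyl chloride (2), CCCCCC(Cl)=O
Why: Friedel–Crafts C-acylation (O-acylation/Fries pathway) of the very electron-rich triol; the two free ring positions of 1 are equivalent and the first acyl group deactivates the ring against a second, so one mono-ketone results.

Step 2
Reactants: 3 1-(2,4,6-trihydroxy-3-methylphenyl)hexan-1-one; 4 formaldehyde; 5 dimethylamine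
Product: 6 1-{3-[(dimethylamino)methyl]-2,4,6-trihydroxy-5-methylphenyl}hexan-1-one (isolated as the inner salt)
Conditions: 37% aq. CH2O (1.05 equiv) premixed with 40% aq. Me2NH (1.2 equiv), EtOH, 0 °C to rt
Reagents that add atoms: formaldehyde (4), C=O; dimethylamine (5), CNC
Why: Mannich aminomethylation at the only remaining ring C–H of the acidic acylphloroglucinol; the zwitterionic product has every ring carbon substituted, carries the future bridge carbon and has its nitrogen protonated (protected from oxidation) for step 3.

Step 3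
Reactants: 6 1-{3-[(dimethylamino)methyl]-2,4,6-trihydroxy-5-methylphenyl}hexan-1-one; 7 trimethyl(2-methylbut-3-en-2-yl)silane
Product: 9 (4R)-6-[(dimethylamino)methyl]-2-hexanoyl-3,5-dihydroxy-4-methyl-4-(3-methylbut-2-en-1-yl)cyclohexa-2,5-dien-1-one, via aryloxy-λ3-iodane 8 (not isolated)
Conditions: Ar*I(OCOCF3)2 (1.05 equiv, whichever enantiomer leads to (4R)-9), 7 (2.5 equiv), CH2Cl2/(CF3)2CHOH 10:1, −40 °C; crystallization of 9 (EtOH)
Reagents that add atoms: trimethyl(2-methylbut-3-en-2-yl)silane (7), C=CC(C)(C)[Si](C)(C)C
Why: Proposed new method: the non-chelated 4-oxygen of zwitterionic 6 displaces one trifluoroacetate on the chiral trivalent-iodine reagent to give 8, an enolonium (phenoxenium) equivalent in which the normally nucleophilic methyl-bearing ortho carbon is electrophilic; the nucleophilic CH2= terminus of 7 attacks this carbon in an associative SN2′ manner as Ar*I leaves, and loss of the silyl group from the β-silyl cation (SE2′, Hosomi–Sakurai sense) unmasks the linear prenyl group; the methyl-bearing carbon is preferred over the ammoniomethyl-bearing one (bulkier, inductively deactivated) and over the acyl-bearing one (electron-poor), and with no ring C–H left neither iodonium ylide formation nor C–H allylation can compete; the two lactamide arms fold over iodine through N–H···O hydrogen bonds and shield one face of the bound ring, so 7 enters from the open face, with the iodane enantiomer chosen to make this the face giving (4R), and crystallization of zwitterionic 9 is relied on to reach a single enantiomer; closest known chemistry: racemic λ3-iodane-mediated dearomatizing ortho-allylation of 2-alkylarenols with allylsilanes, enolonium allylation of ketones with allylsilanes, and enantioselective oxidative dearomatization (Kita-type spirolactonization) with this lactamide iodoarene class.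

Step 4
Reactants: 10 benzene-1,3,5-triol (phloroglucinol); 11 butanoyl chloride
Product: 12 1-(2,4,6-trihydroxyphenyl)butan-1-one
Conditions: AlCl3 (3.5 equiv), PhNO2, 65 °C; ice/aq. HCl quench
Reagents that add atoms: butanoyl chloride (11), CCCC(Cl)=O
Why: Friedel–Crafts mono-acylation of phloroglucinol; all three ring positions are equivalent and the ketone deactivates the ring against further acylation.

Step 5
Reactants: 12 1-(2,4,6-trihydroxyphenyl)butan-1-one; 13 dimethyl sulfate
Product: 14 1-(2,6-dihydroxy-4-methoxyphenyl)butan-1-one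
Conditions: Me2SO4 (1.0 equiv), K2CO3 (1.0 equiv), acetone, rt
Reagents that add atoms: dimethyl sulfate (13), COS(=O)(=O)OC
Why: Williamson O-methylation; the 4-OH is the only hydroxyl not hydrogen-bonded to the ketone, so it is the most acidic and most nucleophilic and is methylated first.

Step 6
Reactants: 9 (4R)-6-[(dimethylamino)methyl]-2-hexanoyl-3,5-dihydroxy-4-methyl-4-(3-methylbut-2-en-1-yl)cyclohexa-2,5-dien-1-one; 14 1-(2,6-dihydroxy-4-methoxyphenyl)butan-1-one
Product: 16 (4R)-6-[(3-butanoyl-2,4-dihydroxy-6-methoxyphenyl)methyl]-2-hexanoyl-3,5-dihydroxy-4-methyl-4-(3-methylbut-2-en-1-yl)cyclohexa-2,5-dien-1-one (the target), via methylidene trione 15 (not isolated)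
Conditions: 14 (2.5 equiv), 1,4-dioxane, 80 °C, N2 sweep
Reagents that add atoms: none
Why: Thermal retro-Mannich (E1cB) loss of Me2NH from the β-aminomethyl trione gives 15, a 2-alkylidene-1,3-dione (ortho-quinone-methide analog), and one of the two equivalent free ring carbons of 14 adds to it (Michael/Friedel–Crafts) and rearomatizes; the quaternary stereocenter has no acidic hydrogen and is untouched, and excess 14 suppresses double alkylation.

**Compound list**
1 | 2-methylbenzene-1,3,5-triol | Cc1c(O)cc(O)cc1O | starting material
2 | hexanoyl chloride | CCCCCC(Cl)=O | starting material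
3 | 1-(2,4,6-trihydroxy-3-methylphenyl)hexan-1-one | CCCCCC(=O)c1c(O)cc(O)c(C)c1O | intermediate
4 | formaldehyde | C=O | starting material
5 | dimethylamine | CNC | starting material
6 | 1-{3-[(dimethylamino)methyl]-2,4,6-trihydroxy-5-methylphenyl}hexan-1-one (drawn neutral; an inner salt) | CCCCCC(=O)c1c(O)c(CN(C)C)c(O)c(C)c1O | intermediate
7 | trimethyl(2-methylbut-3-en-2-yl)silane | C=CC(C)(C)[Si](C)(C)C | starting material
8 | 4-O-[aryl(trifluoroacetoxy)-λ3-iodanyl] derivative of 6, aryl = 2,6-bis[1-(mesitylcarbamoyl)ethoxy]phenyl (aryl group drawn without its configuration) | CCCCCC(=O)c1c(O)c(CN(C)C)c(OI(OC(=O)C(F)(F)F)c2c(OC(C)C(=O)Nc3c(C)cc(C)cc3C)cccc2OC(C)C(=O)Nc2c(C)cc(C)cc2C)c(C)c1O | intermediate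
9 | (4R)-6-[(dimethylamino)methyl]-2-hexanoyl-3,5-dihydroxy-4-methyl-4-(3-methylbut-2-en-1-yl)cyclohexa-2,5-dien-1-one (drawn neutral; an inner salt) | CCCCCC(=O)C1=C(O)[C@](C)(CC=C(C)C)C(O)=C(CN(C)C)C1=O | intermediate
10 | benzene-1,3,5-triol | Oc1cc(O)cc(O)c1 | starting material
11 | butanoyl chloride | CCCC(Cl)=O | starting material
12 | 1-(2,4,6-trihydroxyphenyl)butan-1-one | CCCC(=O)c1c(O)cc(O)cc1O | intermediate
13 | dimethyl sulfate | COS(=O)(=O)OC | starting material
14 | 1-(2,6-dihydroxy-4-methoxyphenyl)butan-1-one | CCCC(=O)c1c(O)cc(OC)cc1O | intermediate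
15 | 2-hexanoyl-3-hydroxy-4-methyl-4-(3-methylbut-2-en-1-yl)-6-methylidenecyclohex-2-ene-1,5-dione; (4S) by the CIP rules in this tautomer, same spatial arrangement as (4R)-9 | CCCCCC(=O)C1=C(O)[C@](C)(CC=C(C)C)C(=O)C(=C)C1=O | intermediate
16 | (4R)-6-[(3-butanoyl-2,4-dihydroxy-6-methoxyphenyl)methyl]-2-hexanoyl-3,5-dihydroxy-4-methyl-4-(3-methylbut-2-en-1-yl)cyclohexa-2,5-dien-1-one | CCCCCC(=O)C1=C(O)[C@](C)(CC=C(C)C)C(O)=C(Cc2c(OC)cc(O)c(C(=O)CCC)c2O)C1=O | target

**Totals**
Total step count: 6. Longest linear sequence: 4 (steps 1, 2, 3, 6); steps 4 and 5 form the second branch.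

**Three steps most likely to fail, each with one fallback**

Step 3 (regio- and face-selectivity of the new dearomatizing prenylation). The face selectivity cannot be predicted with confidence. Fallback, from 3 back to 16: the stereocontrol is moved from the iodane to a traceless chiral amine in the Mannich handle. Compound 3 is condensed with formaldehyde 4 and (S)-N-methyl-1-phenylethylamine to give 1-[2,4,6-trihydroxy-3-methyl-5-({methyl[(1S)-1-phenylethyl]amino}methyl)phenyl]hexan-1-one F1. The same umpolung prenylation with achiral PhI(OCOCF3)2 and 7 then gives two diastereomers. The wanted one, (4R)-2-hexanoyl-3,5-dihydroxy-4-methyl-4-(3-methylbut-2-en-1-yl)-6-({methyl[(1S)-1-phenylethyl]amino}methyl)cyclohexa-2,5-dien-1-one F2, is separated by crystallization or chromatography. Heating F2 with 14 as in step 6 expels the chiral amine through 15 and rejoins the route at 16.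

Step 6 (the thermally released methylidene trione 15 may dimerize or scramble before 14 adds). Fallback, from 9 back to 16: 9 is warmed with TolSO2Na in aqueous AcOH to exchange the amine for a sulfone. This gives 2-hexanoyl-3,5-dihydroxy-4-methyl-4-(3-methylbut-2-en-1-yl)-6-{[(4-methylphenyl)sulfonyl]methyl}cyclohexa-2,5-dien-1-one F3, a stable, purifiable precursor; it is (4S) by the CIP rules because sulfur changes the priorities, with the same spatial arrangement as 9. Treating F3 with 14 and NaHCO3 in MeCN at rt releases 15 slowly by E1cB loss of sulfinate under mild, base-triggered conditions and gives 16.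

Step 5 (over-methylation or a wrong mono-ether). Fallback, from 12 back to 14: 12 is exhaustively methylated (excess Me2SO4, K2CO3, acetone, reflux) to 1-(2,4,6-trimethoxyphenyl)butan-1-one F4. Both methoxy groups ortho to the ketone are then cleaved under chelation control with BCl3 (excess, CH2Cl2, 0 °C to rt), which leaves the para-methoxy group and gives 14.

**Further compounds**
F1 | step 3 | 1-[2,4,6-trihydroxy-3-methyl-5-({methyl[(1S)-1-phenylethyl]amino}methyl)phenyl]hexan-1-one | CCCCCC(=O)c1c(O)c(CN(C)[C@@H](C)c2ccccc2)c(O)c(C)c1O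
F2 | step 3 | (4R)-2-hexanoyl-3,5-dihydroxy-4-methyl-4-(3-methylbut-2-en-1-yl)-6-({methyl[(1S)-1-phenylethyl]amino}methyl)cyclohexa-2,5-dien-1-one | CCCCCC(=O)C1=C(O)[C@](C)(CC=C(C)C)C(O)=C(CN(C)[C@@H](C)c2ccccc2)C1=O
F3 | step 6 | (4S)-2-hexanoyl-3,5-dihydroxy-4-methyl-4-(3-methylbut-2-en-1-yl)-6-{[(4-methylphenyl)sulfonyl]methyl}cyclohexa-2,5-dien-1-one | CCCCCC(=O)C1=C(O)[C@](C)(CC=C(C)C)C(O)=C(CS(=O)(=O)c2ccc(C)cc2)C1=O
F4 | step 5 | 1-(2,4,6-trimethoxyphenyl)butan-1-one | CCCC(=O)c1c(OC)cc(OC)cc1OC
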